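## Structural features

The target is a dimer of two (2S)-7-hydroxy-5-methoxyflavans (2-phenylchromans). One methylene carbon joins C8 of unit A to C6' of unit B, so the two benzo rings form a diarylmethane whose bridge lies between O1 and O7 on one side and between the 5'-OMe and the 7'-OH on the other. There are only two stereocentres, C2 and C2', both S (O1 > phenyl > C3 at each [C@@H]); they sit in different pyran rings, far apart and with no neighbouring stereocentre, so each has to be set by a reagent. The two monomers are constitutionally identical, so the real constitutional difficulty is the unsymmetrical 8→6' junction (not 8→8' or 6→6'); the stereochemical difficulty is twofold absolute control. Several features are fragile: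
- each benzo ring keeps one unsubstituted, very nucleophilic carbon (C6 in unit A, C8' in unit B) that will capture any carbon electrophile set free nearby;
- the bis-ortho-oxygenated diarylmethane bridge can be cleaved by strong acid;
- the phenols are oxidisable;
- both C2–O1 bonds are benzylic ethers, open to hydrogenolysis and acid ionisation.

In each pyran ring C2 carries O1 and the phenyl group and stands β to C4. With a carbonyl at C4 and a C2=C3 double bond (a chromone), C2 becomes the β-carbon of a vinylogous ester, and the C2–phenyl bond can be made by conjugate arylation. The key step uses this in both units at once. The drawn structure and the (2S,2'S) assignment agree; no correction of the target was needed.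

## Logic of the disconnections

13 ⇒ 12. The O7–H and O7'–H bonds are traced back to O–benzyl bonds and C8'–H to C8'–Br. A methoxymethyl ether at O7 was set aside because its acidic removal releases a one-carbon electrophile beside the nucleophilic C6 and C8' positions and because it is at risk in the acid-mediated pyranone closure. Benzyl releases only an inert hydrocarbon. The bromine is the blocking atom that fixes the 6'-linkage earlier. All three groups fall in one hydrogenolysis, so the blocking atom costs no step at the end. The forward step must stop short of the benzylic C2–O1 and C2'–O1' bonds.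

12 ⇒ 11 ⇒ 10. The C4–H and C4'–H bonds are traced back to C4–OH and then to C4=O. The carbonyl is what makes C2 an acceptor carbon, so it has to be present in the key step and excised afterwards. The forward reduction and ionic deoxygenation must leave C2 untouched (no retro-oxa-Michael opening, no ionisation at C2) and must not cleave the bridge.

10 ⇒ 8 + 9. Both C2–C(phenyl) bonds are cut. This removes both stereocentres and both phenyl groups in one operation and leads to 8, which is achiral and flat in each half. The forward step needs catalyst-controlled facial selectivity twice, 1,4- rather than 1,2-addition, tolerance of the aryl bromide and a non-basic medium.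

8 ⇒ 6 (through 7). In each pyranone O1–C2 and C2–C3 are cut; C2 is a one-carbon unit at the formate oxidation level. This removes both heterocycles and leaves two o-hydroxyaryl methyl ketones. The closure is unambiguous only if the sole free phenols in 6 are those ortho to the acetyl groups, which holds because O7 and O7' are already benzylated.

6 ⇒ 5 + 3. The bond between the bridge carbon and C6' is cut. The CH2 stays on ring A as an ortho-hydroxybenzyl alcohol (a latent ortho-quinone methide), and ring B becomes an arene whose only unsubstituted carbon is the one wanted. Both acetyl groups are already in place, so no late ring acylation of uncertain regiochemistry is needed. The forward step must favour cross-alkylation over self-alkylation of 5.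

5 ⇒ 4 ⇒ 2. C3–CH2OH is traced back to C3–CHO and then to C3–H. The carbon ortho to the chelated phenol can be formylated with ortho specificity, which fixes the 8-linkage of unit A. The forward steps need ring formylation rather than reaction at the acetyl group, and aldehyde-selective reduction.

3 ⇒ 2. The C3–Br bond is cut. Bromine occupies the more reactive position between OH and OBn, so the later C–C bond can only go to C5, which becomes C6' of unit B. The forward step needs clean monobromination at C3.

2 ⇒ 1. The O4–benzyl bond is cut. The forward step needs selectivity for the non-chelated hydroxyl. Both halves of the dimer thus come from 1.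

## Other disconnections considered

Alternative 1: The cut is at the two C3–C4 bonds, with the two O1–C2 bonds closed later. In the forward key step a dianion generated α to two benzylic phenylsulfonyl groups opens two molecules of (S)-styrene oxide A2 at the unsubstituted carbon. This gives the bis(γ-hydroxy sulfone) A1 with R carbinols. De-allylation of the O1 phenols, twofold Mitsunobu closure with inversion (R to S), reductive desulfonylation and debenzylation would follow.
- In favour: the absolute configuration comes from a cheap enantiopure building block, and no C4 oxygen has to be removed.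
- Against: the dianion needs two benzylic sulfones at doubly ortho-oxygenated positions of an assembled hexa-oxygenated diarylmethane; both carbanions are hindered nucleophiles toward an epoxide; Mitsunobu displacement at a benzylic carbinol can leak through an ionised pathway at each of two centres; three kinds of oxygen protection are needed; and four operations follow the key step.
- Comparison: on the source of chirality this plan is the better one, since the enantiopurity is bought and no ligand has to be matched to the substrate. On mechanism it sets the centres by a stereospecific substitution with inversion, whereas the chosen plan uses a catalyst-controlled insertion. On step economy and on the number of protecting-group types the chosen plan is shorter.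

Alternative 2: The cut removes the whole benzo ring of unit B, at C6'–C7' and C4a'–C5' with the ring closed by a 6π step. In the forward key step a ring-fused cyclobutenone that already carries the C2' stereocentre opens thermally to a vinylketene. This adds to a methoxyalkyne bearing the complete unit A; four-electron opening, six-electron closure and tautomerisation give the 7-O-benzyl target A3, with the 7'-phenol free.
- In favour: the 8→6' junction, the 5'-OMe and the 7'-OH are written into the alkyne, so the linkage regiochemistry is fixed by construction. The unit B phenol appears unprotected, and one debenzylation ends the synthesis.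
- Against: each partner must be made enantiopure on its own, so there are two separate asymmetric syntheses. One partner is a sensitive ynol ether on an electron-rich flavan; the other is a strained bicyclic cyclobutenone with no short access. The thermal step has to spare the benzylic C2–O1 bond.
- Comparison: on certainty of the linkage it is the equal of the chosen plan, which reaches the same certainty with a blocking bromine. On the endgame it is the better plan (one step after the key step against three). On overall step count, and on setting both stereocentres in a single operation, the chosen plan is better.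

Alternative 3: The cut is at both O1–C2 bonds, then at C3=C4 by metathesis. In the forward key step the two C8a phenoxides of a bis(2-vinylphenol) attack an iridium-bound 1-phenylallyl fragment at its phenyl-bearing end (catalyst from [Ir(cod)Cl]2 and a chiral phosphoramidite). This gives the bis[(S)-1-phenylallyl] aryl ether A4. Twofold ring-closing metathesis (second-generation Grubbs catalyst) and one hydrogenation that saturates C3=C4 and removes the benzyl groups would finish.
- In favour: branched-selective iridium allylic etherification of phenoxides is a dependable reaction class; no C4 oxygen has to be removed; and the endgame is two operations.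
- Against: the unit A phenoxide is flanked by the bridge and a vinyl group and is a hindered nucleophile. The bis(2-vinylphenol) needs two formylation–olefination sequences and differentiated phenols, and is prone to polymerisation. The 2-phenyl-2H-chromenes formed by metathesis can open reversibly to ortho-quinone methides, which would erase C2, and their allylic-benzylic C2–O bond is more exposed to hydrogenolysis than that of a flavan.
- Comparison: on stereocontrol it is the equal of the chosen plan, since both rely on two independent catalyst-controlled events. On the endgame it is the better plan. On access to the precursor and on configurational stability of the intermediates the chosen plan is better.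

Key step: step 7

Assumptions (remarks on the chemistry):
- The (S,S) hand of the diene is written as the one expected to give 2S by the usual facial model for this ligand class. The sense depends only on the ligand hand, so if a trial on a monomeric chromone shows the opposite, the (R,R) ligand is used with nothing else changed.
- C4 and C4' of 11 are left undefined because both carbinols are removed in step 9.

## Route

Step 1
Reactants: 1 2,4-dihydroxy-6-methoxyacetophenone
Product: 2 1-[4-(benzyloxy)-2-hydroxy-6-methoxyphenyl]ethan-1-one
Conditions: BnBr (1.05 equiv), K2CO3 (1.2 equiv), acetone, reflux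
Reagents that add atoms: benzyl bromide, BrCc1ccccc1
Why: Williamson ether synthesis; the 2-OH is locked in a hydrogen bond to the acetyl carbonyl and is far less acidic and nucleophilic than the 4-OH, so mono-benzylation at O4 should be clean.

Step 2
Reactants: 2 1-[4-(benzyloxy)-2-hydroxy-6-methoxyphenyl]ethan-1-one
Product: 3 1-[4-(benzyloxy)-3-bromo-2-hydroxy-6-methoxyphenyl]ethan-1-one
Conditions: NBS (1.0 equiv), MeCN, 0 °C to rt, dark
Reagents that add atoms: N-bromosuccinimide, O=C1CCC(=O)N1Br
Why: Electrophilic aromatic bromination; in 2-hydroxy-4,6-dialkoxyacetophenones halogenation goes to the carbon between the chelated OH and the 4-alkoxy group (C3), which is less hindered than C5 between two ethers, and the site is to be confirmed by NOE (remaining aryl H next to both OCH3 and OCH2Ph) before use.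

Step 3
Reactants: 2 1-[4-(benzyloxy)-2-hydroxy-6-methoxyphenyl]ethan-1-one
Product: 4 3-acetyl-6-(benzyloxy)-2-hydroxy-4-methoxybenzaldehyde
Conditions: MgCl2 (2 equiv), Et3N (4 equiv), (CH2O)n (7 equiv), MeCN, reflux; aq. HCl work-up
Reagents that add atoms: formaldehyde (as paraformaldehyde), C=O
Why: Magnesium phenoxide-mediated ortho-formylation; formaldehyde is delivered inside the magnesium phenoxide chelate, so attack can occur only at the one free carbon ortho to O2 (C3), and a second formaldehyde oxidises the hydroxymethyl intermediate by hydride transfer.

Step 4
Reactants: 4 3-acetyl-6-(benzyloxy)-2-hydroxy-4-methoxybenzaldehyde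
Product: 5 1-[4-(benzyloxy)-2-hydroxy-3-(hydroxymethyl)-6-methoxyphenyl]ethan-1-one
Conditions: NaBH4 (1 equiv), THF/MeOH 4:1, 0 °C; aq. NH4Cl
Reagents that add atoms: none
Why: Chemoselective borohydride reduction; the aldehyde is much more electrophilic than the doubly ortho-substituted, phenoxide-deactivated aryl methyl ketone, so only the formyl group should be reduced at 0 °C, and 5 is used without storage.

Step 5
Reactants: 5 1-[4-(benzyloxy)-2-hydroxy-3-(hydroxymethyl)-6-methoxyphenyl]ethan-1-one, 3 1-[4-(benzyloxy)-3-bromo-2-hydroxy-6-methoxyphenyl]ethan-1-one
Product: 6 bis-acetophenone 1-[3-{[5-acetyl-2-(benzyloxy)-3-bromo-4-hydroxy-6-methoxyphenyl]methyl}-4-(benzyloxy)-2-hydroxy-6-methoxyphenyl]ethan-1-one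
Conditions: TsOH·H2O (10 mol%), ClCH2CH2Cl, 50 °C; slow addition of 5 to 3 (3 equiv)
Reagents that add atoms: none
Why: Acid-catalysed Friedel–Crafts benzylation through an ortho-quinone methide or benzylic cation; 5 ionises easily (cation flanked by OH and OBn, para to OMe) and 3 has a single unsubstituted ring carbon (C5), so the new aryl–CH2 bond can form only there, while slow addition of 5 to excess 3 should suppress self-alkylation of 5 at its own C5.

Step 6
Reactants: 6 bis-acetophenone 1-[3-{[5-acetyl-2-(benzyloxy)-3-bromo-4-hydroxy-6-methoxyphenyl]methyl}-4-(benzyloxy)-2-hydroxy-6-methoxyphenyl]ethan-1-one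
Product: 8 bis-chromone 7-(benzyloxy)-8-{[7-(benzyloxy)-8-bromo-5-methoxy-4-oxo-4H-chromen-6-yl]methyl}-5-methoxy-4H-chromen-4-one, via bis-enaminone 7 (not isolated)
Conditions: Me2NCH(OMe)2 (8 equiv), toluene, 100 °C; evaporate; conc. aq. HCl, CH2Cl2, rt
Reagents that add atoms: N,N-dimethylformamide dimethyl acetal, COC(OC)N(C)C
Why: Enaminone formation at both methyl ketones, then acid-promoted addition–elimination of each chelated phenol onto the β-carbon with loss of dimethylamine (standard chromone synthesis); only the hydroxyls ortho to the acyl groups are free, so both closures are unambiguous, and benzyl ethers and the aryl bromide are inert to both stages.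

Step 7
Reactants: 8 bis-chromone 7-(benzyloxy)-8-{[7-(benzyloxy)-8-bromo-5-methoxy-4-oxo-4H-chromen-6-yl]methyl}-5-methoxy-4H-chromen-4-one, 9 phenylboronic acid
Product: 10 (2S,2'S)-bis-flavanone (2S)-7-(benzyloxy)-8-{[(2S)-7-(benzyloxy)-8-bromo-5-methoxy-4-oxo-2-phenyl-3,4-dihydro-2H-chromen-6-yl]methyl}-5-methoxy-2-phenyl-2,3-dihydro-4H-chromen-4-one
Conditions: 9 (6 equiv), Rh(acac)(C2H4)2 (10 mol%), (1S,4S)-2,5-diphenylbicyclo[2.2.2]octa-2,5-diene (11 mol%), 1,4-dioxane/H2O 10:1, 60 °C
Reagents that add atoms: none
Why: Hayashi–Miyaura conjugate addition, the closest known case being the rhodium/chiral-diene-catalysed addition of arylboronic acids to chromones to give flavanones. Phenyl passes from boron to the diene-bound monovalent rhodium hydroxide, the chromone C2=C3 bond coordinates and inserts into the Rh–phenyl bond with phenyl going to the β-carbon C2, and water protonates the rhodium oxa-π-allyl to release the flavanone and regenerate Rh–OH. No ring is closed. Each new stereocentre (C2 and C2') is set by the chiral diene, which leaves one face of the bound enone open in the insertion step, the (S,S) hand being chosen for 2S at both sites. The two chromones are insulated by the CH2 bridge and react independently, so a minor event at either site gives only a separable diastereomer and the enantiopurity of the (2S,2'S) product should exceed that of a single addition. The step needs 1,4- rather than 1,2-addition, which the polarised vinylogous ester and the aryl–rhodium species provide, and it needs the C8'–Br bond to stay intact, which is expected because monovalent rhodium aryls do not add oxidatively to a hindered aryl bromide under these conditions. The absence of base avoids opening of the pyranones of 8 and retro-oxa-Michael racemisation of 10; the electron-rich chromones are slow acceptors, hence excess 9 and 60 °C.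

Step 8
Reactants: 10 (2S,2'S)-bis-flavanone (2S)-7-(benzyloxy)-8-{[(2S)-7-(benzyloxy)-8-bromo-5-methoxy-4-oxo-2-phenyl-3,4-dihydro-2H-chromen-6-yl]methyl}-5-methoxy-2-phenyl-2,3-dihydro-4H-chromen-4-one
Product: 11 bis(flavan-4-ol) (2S)-7-(benzyloxy)-8-{[(2S)-7-(benzyloxy)-8-bromo-4-hydroxy-5-methoxy-2-phenyl-3,4-dihydro-2H-chromen-6-yl]methyl}-5-methoxy-2-phenyl-3,4-dihydro-2H-chromen-4-ol (C4/C4' epimer mixture)
Conditions: NaBH4 (4 equiv), THF/MeOH 1:1, 0 °C
Reagents that add atoms: none
Why: Hydride reduction of the two aryl ketones, expected mainly 2,4-cis but irrelevant since both carbinols are removed next; low temperature and short contact keep the mildly basic medium from opening the pyranones by retro-oxa-Michael, so C2 and C2' should be untouched.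

Step 9
Reactants: 11 bis(flavan-4-ol) (2S)-7-(benzyloxy)-8-{[(2S)-7-(benzyloxy)-8-bromo-4-hydroxy-5-methoxy-2-phenyl-3,4-dihydro-2H-chromen-6-yl]methyl}-5-methoxy-2-phenyl-3,4-dihydro-2H-chromen-4-ol (C4/C4' epimer mixture)
Product: 12 (2S)-7-(benzyloxy)-8-{[(2S)-7-(benzyloxy)-8-bromo-5-methoxy-2-phenyl-3,4-dihydro-2H-chromen-6-yl]methyl}-5-methoxy-2-phenyl-3,4-dihydro-2H-chromene
Conditions: Et3SiH (6 equiv), CF3CO2H (10 equiv), CH2Cl2, −20 to 0 °C
Reagents that add atoms: none
Why: Ionic hydrogenation; each C4 carbinol ionises to a benzylic cation stabilised by O1, the ortho 5-OMe and the para 7-OBn and is trapped by hydride from the silane, C2 is not involved, and aryl benzyl ethers and the aryl bromide tolerate the cold acid.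

Step 10
Reactants: 12 (2S)-7-(benzyloxy)-8-{[(2S)-7-(benzyloxy)-8-bromo-5-methoxy-2-phenyl-3,4-dihydro-2H-chromen-6-yl]methyl}-5-methoxy-2-phenyl-3,4-dihydro-2H-chromene
Product: 13 (2S)-8-{[(2S)-7-hydroxy-5-methoxy-2-phenyl-3,4-dihydro-2H-chromen-6-yl]methyl}-5-methoxy-2-phenyl-3,4-dihydro-2H-chromen-7-ol
Conditions: H2 (1 atm), Pd/C (10 wt% Pd), NaOAc (3 equiv), EtOAc/MeOH 1:1, rt
Reagents that add atoms: none
Why: Heterogeneous hydrogenolysis cleaves both aryl benzyl ethers and the aryl C–Br bond in one operation; NaOAc takes up the HBr so the medium stays non-acidic and the benzylic C2–O1 ethers should survive, and no stereocentre is touched.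

## Compound list

1 | 2,4-dihydroxy-6-methoxyacetophenone | COc1cc(O)cc(O)c1C(C)=O | starting material
2 | 1-[4-(benzyloxy)-2-hydroxy-6-methoxyphenyl]ethan-1-one | COc1cc(OCc2ccccc2)cc(O)c1C(C)=O | intermediate
3 | 1-[4-(benzyloxy)-3-bromo-2-hydroxy-6-methoxyphenyl]ethan-1-one | COc1cc(OCc2ccccc2)c(Br)c(O)c1C(C)=O | intermediate
4 | 3-acetyl-6-(benzyloxy)-2-hydroxy-4-methoxybenzaldehyde | COc1cc(OCc2ccccc2)c(C=O)c(O)c1C(C)=O | intermediate
5 | 1-[4-(benzyloxy)-2-hydroxy-3-(hydroxymethyl)-6-methoxyphenyl]ethan-1-one | COc1cc(OCc2ccccc2)c(CO)c(O)c1C(C)=O | intermediate
6 | bis-acetophenone 1-[3-{[5-acetyl-2-(benzyloxy)-3-bromo-4-hydroxy-6-methoxyphenyl]methyl}-4-(benzyloxy)-2-hydroxy-6-methoxyphenyl]ethan-1-one | COc1cc(OCc2ccccc2)c(Cc2c(OCc3ccccc3)c(Br)c(O)c(C(C)=O)c2OC)c(O)c1C(C)=O | intermediate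
7 | bis-enaminone (2E)-1-[3-({5-[(2E)-3-(dimethylamino)prop-2-enoyl]-2-(benzyloxy)-3-bromo-4-hydroxy-6-methoxyphenyl}methyl)-4-(benzyloxy)-2-hydroxy-6-methoxyphenyl]-3-(dimethylamino)prop-2-en-1-one | COc1cc(OCc2ccccc2)c(Cc2c(OCc3ccccc3)c(Br)c(O)c(C(=O)/C=C/N(C)C)c2OC)c(O)c1C(=O)/C=C/N(C)C | intermediate (not isolated)
8 | bis-chromone 7-(benzyloxy)-8-{[7-(benzyloxy)-8-bromo-5-methoxy-4-oxo-4H-chromen-6-yl]methyl}-5-methoxy-4H-chromen-4-one | COc1cc(OCc2ccccc2)c(Cc2c(OCc3ccccc3)c(Br)c3c(c2OC)C(=O)C=CO3)c2c1C(=O)C=CO2 | intermediate
9 | phenylboronic acid | OB(O)c1ccccc1 | starting material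
10 | (2S,2'S)-bis-flavanone (2S)-7-(benzyloxy)-8-{[(2S)-7-(benzyloxy)-8-bromo-5-methoxy-4-oxo-2-phenyl-3,4-dihydro-2H-chromen-6-yl]methyl}-5-methoxy-2-phenyl-2,3-dihydro-4H-chromen-4-one | COc1cc(OCc2ccccc2)c(Cc2c(OCc3ccccc3)c(Br)c3c(c2OC)C(=O)C[C@@H](c2ccccc2)O3)c2c1C(=O)C[C@@H](c1ccccc1)O2 | intermediate
11 | bis(flavan-4-ol), 2S and 2'S, C4 and C4' epimer mixture | COc1cc(OCc2ccccc2)c(Cc2c(OCc3ccccc3)c(Br)c3c(c2OC)C(O)C[C@@H](c2ccccc2)O3)c2c1C(O)C[C@@H](c1ccccc1)O2 | intermediate
12 | (2S)-7-(benzyloxy)-8-{[(2S)-7-(benzyloxy)-8-bromo-5-methoxy-2-phenyl-3,4-dihydro-2H-chromen-6-yl]methyl}-5-methoxy-2-phenyl-3,4-dihydro-2H-chromene | COc1cc(OCc2ccccc2)c(Cc2c(OCc3ccccc3)c(Br)c3c(c2OC)CC[C@@H](c2ccccc2)O3)c2c1CC[C@@H](c1ccccc1)O2 | intermediate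
13 | (2S)-8-{[(2S)-7-hydroxy-5-methoxy-2-phenyl-3,4-dihydro-2H-chromen-6-yl]methyl}-5-methoxy-2-phenyl-3,4-dihydro-2H-chromen-7-ol | COc1cc(O)c(Cc2c(O)cc3c(c2OC)CC[C@@H](c2ccccc2)O3)c2c1CC[C@@H](c1ccccc1)O2 | target

## Step count and least certain steps

Total step count: 10. Longest linear sequence: 9 steps (steps 1, 3, 4, 5, 6, 7, 8, 9, 10); step 2 is a one-step branch from 2.

Step 7 (key). The most likely failure is slow or incomplete second addition, because both chromones are electron-rich and weak acceptors, with protodeboronation of 9 consuming the aryl donor. Facial selectivity may also be insufficient at one site. Configuration would be lost by ring opening if the medium turns basic. Fallback: form O1–C2 instead of C2–phenyl. Starting from 6, twofold C-carboxylation of the methyl ketones (LiN(SiMe3)2, Boc2O) gives the bis(β-keto tert-butyl ester) F1. Knoevenagel condensation with benzaldehyde (piperidinium acetate) gives the bis(benzylidene) compound F2. A cinchona-derived bifunctional thiourea, in the pseudoenantiomeric form that leads to 2S, catalyses the twofold intramolecular oxa-Michael addition to the bis(3-tert-butoxycarbonyl flavanone) F3. Warming with TsOH removes the ester groups with loss of 2-methylpropene and CO2, and the route is rejoined at 10.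

Step 5. Self-alkylation and oligomerisation of 5 through its own free C5 may compete with attack by the hindered C5 of 3; transfer or loss of bromine under acid is a lesser risk. Fallback: reductive Friedel–Crafts alkylation from 4, whose ring is deactivated by the formyl group and cannot alkylate itself. 4 and 3 are combined in CF3CO2H/Et3SiH/CH2Cl2 at 0 °C; C5 of 3 adds to the protonated aldehyde to give the diaryl carbinol F4, which ionises and is reduced in the same flask. The route is rejoined at 6 without passing through 5.

Step 3. Aldol-type hydroxymethylation of the acetyl group under the magnesium/amine conditions, or sluggish reaction of the hydrogen-bonded phenol, may lower conversion. Fallback: aminomethylation in place of formylation. Starting from 2, N,N-dimethylmethyleneiminium iodide gives the Mannich base F5 ortho to the phenol. Heating F5 with 3 in toluene expels dimethylamine, and the resulting ortho-quinone methide is trapped at C5 of 3. The route is rejoined at 6, bypassing 4 and 5.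

Step 9. Ipso-protonation of the electron-rich diarylmethane followed by hydride capture would cleave the bridge irreversibly; partial loss or migration of benzyl groups and ionisation at C2 are further acid-driven risks. Fallback: avoid strong acid. Starting from 11, acetylation (Ac2O, pyridine) gives the bis(C4 acetate) F6. Hydrogenolysis (H2, Pd/C, NaOAc) removes the benzylic acetates together with the benzyl ethers and the bromine, and the route is rejoined at 13.

Step 10. Over-reduction by hydrogenolytic opening of the benzylic C2–O1 bonds, or stalling of the debenzylation through catalyst poisoning by bromide, are the likely problems. Fallback: no hydrogenation. Starting from 12, radical hydrodebromination (Bu3SnH, AIBN, toluene, 80 °C) gives the bromine-free dibenzyl ether F7. Lewis-acid debenzylation (BCl3, pentamethylbenzene, CH2Cl2, −78 °C) then rejoins the route at 13.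

## Further compounds

F1 | step 7 | bis(β-keto tert-butyl ester) of 6 | COc1cc(OCc2ccccc2)c(Cc2c(OCc3ccccc3)c(Br)c(O)c(C(=O)CC(=O)OC(C)(C)C)c2OC)c(O)c1C(=O)CC(=O)OC(C)(C)C
F2 | step 7 | bis(benzylidene β-keto tert-butyl ester), alkene geometry undefined | COc1cc(OCc2ccccc2)c(Cc2c(OCc3ccccc3)c(Br)c(O)c(C(=O)C(=Cc3ccccc3)C(=O)OC(C)(C)C)c2OC)c(O)c1C(=O)C(=Cc1ccccc1)C(=O)OC(C)(C)C
F3 | step 7 | (2S,2'S)-bis(3-tert-butoxycarbonyl flavanone), C3 and C3' undefined | COc1cc(OCc2ccccc2)c(Cc2c(OCc3ccccc3)c(Br)c3c(c2OC)C(=O)C(C(=O)OC(C)(C)C)[C@@H](c2ccccc2)O3)c2c1C(=O)C(C(=O)OC(C)(C)C)[C@@H](c1ccccc1)O2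
F4 | step 5 | diaryl carbinol from 4 and 3, racemic at the carbinol carbon | COc1cc(OCc2ccccc2)c(C(O)c2c(OCc3ccccc3)c(Br)c(O)c(C(C)=O)c2OC)c(O)c1C(C)=O
F5 | step 3 | 1-{4-(benzyloxy)-3-[(dimethylamino)methyl]-2-hydroxy-6-methoxyphenyl}ethan-1-one | COc1cc(OCc2ccccc2)c(CN(C)C)c(O)c1C(C)=O
F6 | step 9 | bis(C4 acetate) of 11, 2S and 2'S, C4 and C4' epimer mixture | COc1cc(OCc2ccccc2)c(Cc2c(OCc3ccccc3)c(Br)c3c(c2OC)C(OC(C)=O)C[C@@H](c2ccccc2)O3)c2c1C(OC(C)=O)C[C@@H](c1ccccc1)O2
F7 | step 10 | (2S,2'S)-7,7'-di-O-benzyl target (bromine-free) | COc1cc(OCc2ccccc2)c(Cc2c(OCc3ccccc3)cc3c(c2OC)CC[C@@H](c2ccccc2)O3)c2c1CC[C@@H](c1ccccc1)O2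
A1 | alternative 1 | bis(γ-hydroxy sulfone) with (R)-carbinols | COc1cc(OCc2ccccc2)c(Cc2c(OCc3ccccc3)cc(OCC=C)c(C(S(=O)(=O)c3ccccc3)C[C@H](c3ccccc3)O)c2OC)c(OCC=C)c1C(S(=O)(=O)c1ccccc1)C[C@H](c1ccccc1)O
A2 | alternative 1 | (S)-styrene oxide | C1[C@@H](O1)c1ccccc1
A3 | alternative 2 | 7-O-benzyl target (unit A benzylated, unit B phenol free) | COc1cc(OCc2ccccc2)c(Cc2c(O)cc3c(c2OC)CC[C@@H](c2ccccc2)O3)c2c1CC[C@@H](c1ccccc1)O2
A4 | alternative 3 | bis[(S)-1-phenylallyl] aryl ether | COc1cc(OCc2ccccc2)c(Cc2c(OCc3ccccc3)cc(O[C@H](c3ccccc3)C=C)c(C=C)c2OC)c(O[C@H](c2ccccc2)C=C)c1C=C
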